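33.0% of the Q charged stands as L at the end of the earlier runs, the mean of the last readings; call this the plateau share. Those last readings lie within a point of one another although Z goes from 0.57 mol% to 0.95 mol%.

| flask | Q | G | Z | remark | time |
|---|---|---|---|---|---|
| larch | 0.50 M | 0.25 M | 0.57 mol% | run made earlier |  |
| ash | 0.50 M | 0.25 M | 0.7 mol% | run made earlier |  |
| cedar | 0.50 M | 0.25 M | 0.95 mol% | run made earlier |  |
| Sunday's | 0.50 M | 0.250 M | 0.5 mol% |  | 15 h |
| Friday's | 0.50 M | 0.250 M | 1 mol% |  | 15 h |

| larch: time / h | larch: L / % | ash: time / h | ash: L / % | cedar: time / h | cedar: L / % |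
|---|---|---|---|---|---|
| 1.33 | 22.9 | 1.33 | 24.3 | 1.33 | 27.8 |
| 2.50 | 29.1 | 2.50 | 32.0 | 2.50 | 32.4 |
| 4.00 | 32.7 | 4.00 | 32.8 | 4.00 | 32.8 |
| 8.00 | 32.9 | 8.00 | 33.2 | 8.00 | 33.3 |
| 15.0 | 32.6 | 15.0 | 33.5 | 15.0 | 32.8 |

(each reading ± 0.5 percentage points)

- the average divides the monomer in chains by the number of chains begun, living and dead together
- steps that have been proposed: G + Q -> J; Q + Z -> X; Q + E -> L + E; Q + Z -> E + L; L + E -> Q + E
- the earlier runs do not show the number of chains; that part of a forecast is a guess

- which of the two ends with the longer chains by the average number of monomer units in a chain (chains begun, living or dead) ("neither" if they lie within 10%) (Sunday's / Friday's / neither)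
- average number of monomer units in a chain (chains begun, living or dead) at the end, Sunday's
- average number of monomer units in a chain (chains begun, living or dead) at the end, Friday's

Build the ladder of times first. Treat the gap between L and the plateau as shrinking exponentially, and take its rate from the first reading: 0.892 h⁻¹ in larch and 1.39 h⁻¹ in cedar. The rate climbs with the loading, so scale it in proportion. Friday's then has a time constant of 0.682 h, and Sunday's a longer one of 1.28 h. The 15 h allowed is 11.7 of Sunday's time constants, so expect both flasks to end on the plateau. Larch shows what that looks like: 32.9% at 8.00 h and 32.6% at 15.0 h, a step inside the scatter of 0.5 percentage points.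

Now write the balance of Z, the limiting reagent for chains, whose loading is far below the plateau share. Z charged equals Z left plus E plus X. A chain begins when Q meets Z, so chains begun are at most the Z charged. Both L and Z are counted on the Q charged, so Q cancels: divide the plateau share by the loading to estimate the shortest average the balance allows, a floor that carries the scatter of the readings. That gives 65.9 units for Sunday's and 33.0 for Friday's, so expect Sunday's chains to come out twice as long, provided Z splits alike in both flasks. The split of Z between E and X stays unseen in these runs.

The forecast says Sunday's, with 76 against 38 units: “The factor of two between runs is firm.”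

The flasks give Sunday's, with 67.5 and 33.7 units.

    G + Q → J (k = 38.0 M⁻¹ h⁻¹)
    Q + Z → X (k = 0.180 M⁻¹ h⁻¹)
    Q + E → L + E, rate k3*[E]*[Q] (k = 380 M⁻¹ h⁻¹)
    Q + Z → E + L (k = 10.0 M⁻¹ h⁻¹)
    L + E → Q + E, rate k5*[E] as long as [L] is above zero (k = 32.0 h⁻¹)

Both lengths lie above the reckoned floors. At the end of Sunday's, Z stands at 0% of its charge and X at 0.00884% of the Q charged, against a loading of 0.5 mol%. Repeat the division on a further flask, like Sunday's but with 1.2 mol% of Z: the plateau share over that loading gives a floor of 27.5 units. That flask ends with L at 33.1% of the Q charged, Z at 0% of its charge and chains of 28.1 units.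

(The runs are calculated for an exercise.)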